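## The problem

The target is a sesquineolignan whose centre is a cis-fused 3,7-dioxabicyclo[3.3.0]octane (furofuran: bridgeheads C1 and C5, aryl-bearing C2 and C6, methylenes C4 and C8, ring oxygens O3 and O7). C6 carries a syringyl ring, and the aryl ring on C2 is also the benzo ring of a 7-methoxy-2,3-dihydrobenzofuran with a guaiacyl group on its C2 and a hydroxymethyl group on its C3. Six stereocentres must be set: (1R,2S,5R,6S) in the furofuran, which places both aryl groups exo, and (2S,3S) in the dihydrobenzofuran, which places aryl and hydroxymethyl cis. The furofuran centres are contiguous, so a fixed bridgehead pair C1/C5 can direct C2 and C6, each aryl group going to the convex face as its oxolane closes. The dihydrobenzofuran pair is insulated from them by an aromatic ring and needs its own source of asymmetry; because cis is the less stable arrangement, it must be formed under kinetic control and not be exposed to base while a carbonyl group sits on C3. The three benzylic C–O bonds (C2–O3, C6–O7, benzofuran C2–O1) are all para to an oxygen donor: acid ionises them, hydrogenolysis cuts them, and a free para phenol in base opens them to quinone methides, so the phenols stay masked to the end and the late steps avoid acid, hydrogen and strong base. The enabling feature is that C1 and C5 each carry one CH(O)Ar arm and one CH2O arm: C4–C5–C1–C8 is the carbon chain of a butenolide (C8 the lactone carbonyl, C4 the acetal carbon), and C6 and C2 are aldehyde carbons, so C5–C6 can be made by conjugate addition of an acyl anion equivalent and C1–C2 by aldol capture of the resulting enolate.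

## Retrosynthesis

**20 to 18.** No skeletal bond is cut. The two phenols of 20 are traced to the triisopropylsilyl ethers of 19, and the hydroxymethyl group of 19 to the methyl ester of 18. Silyl ethers are preferred to benzyl ethers because hydrogenolysis would also cut the benzylic ring C–O bonds. The ester is reduced before desilylation so that the cis ester never meets fluoride base. The forward steps must be a non-basic hydride reduction and a buffered fluoride cleavage.

**18 to 17.** The benzofuran C2–C3 bond is cut, leading to aryldiazoacetate 17, whose carbene inserts into the benzylic C–H of the ortho ether. Against oxidative phenol coupling (trans, no absolute control) or an O-alkylative closure (two centres to be preset), this cut creates both centres in one catalyst-controlled event that is intrinsically cis-selective. The ether that protected the phenol becomes benzofuran C2 and its guaiacyl group, so 17 is simpler by one ring and two stereocentres. The forward reaction has to discriminate the two benzylic hydrogens and the two carbene faces.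

**17 to 15.** The aryl–CH2 bond is cut. Diazo ester 17 comes from arylacetate 16 by diazo transfer, and 16 from aryl iodide 15 and the zinc enolate of methyl acetate. An iodide is chosen as the handle because it is inert to enolates, borohydride, mercury salts and sulfonylation, and so can be carried from a commercial aldehyde.

**15 to 14.** The two benzylic C–O bonds C2–O3 and C6–O7 are cut, giving tetraol 14. Closing the rings at the benzylic carbons, rather than setting these centres beforehand, means that 14 needs defined configuration only at C1 and C5. The forward reaction must place each aryl group exo.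

**14 to 12.** No skeletal bond is cut. Tetraol 14 is the full reduction product of keto lactone 13, whose ketone is unmasked from the dithiane of 12. The lactone acetal of 12 is recognised as a ring that holds C1 and C5 trans and disappears on reduction, releasing the auxiliary.

**12 to 3, 9 and 8.** The bonds C5–C6 and C1–C2 are cut in one operation. Lithiated dithiane 10, made from 3, adds to butenolide 9 to give enolate 11, which is trapped by aldehyde 8. Compared with stepwise aldol or alkylation routes to 2,3-disubstituted butane-1,4-diols, this cut draws all ten backbone carbons and both aryl groups from three pieces of similar size. It also takes the absolute configuration from a commercial crystalline auxiliary. The forward reaction must be anti twice.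

**Fragments.** Dithiane 3 comes from silylated syringaldehyde 2, and 2 from syringaldehyde 1. Aldehyde 8 is cut at its benzyl–O bond into 5-iodovanillin 7 and benzyl alcohol 6; 6 comes from vanillin 4 through silyl ether 5.

## Roads not taken

**Alternative 1:** Cut O7–C6 and C5–C6, with C4 at the enol ether level. Forward: the hydroxyl of the enantiopure 2-aryl-3-hydroxymethyl-2,3-dihydrofuran A2 exchanges with the dimethyl acetal A3 under Me3SiOTf, the enol ether carbon attacks the oxocarbenium ion, and Et3SiH reduces the resulting cation at C4, giving furofuran A1.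

- Merits: one flask closes the second oxolane, and C5 and C6 are set within a bicyclic transition state. C6 is therefore better defined than in the chosen plan, where it is settled only in the ring closure of step 9.
- Weak points: A2 has two contiguous stereocentres that need their own asymmetric sequence, whereas butenolide 9 is bought. The 2-aryl-dihydrofuran C–O bond of A2 is itself ionisable under Me3SiOTf. A para-silyloxybenzyl ether would not survive the Lewis acid, which is why A1 carries a plain benzyl ether. Carbene insertion into that ether would give a 2-phenyl, not a 2-guaiacyl, benzofuran. The benzyl group would have to be removed without hydrogenolysis (aryl iodide and benzylic ethers present) and replaced.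
- Comparison: the chosen plan offsets its weaker control of C6 with commercial chirality, a vanillyl ether that serves from the start to the insertion, and no strong Lewis acid.

**Alternative 2:** Cut C1–C5 and C6–O7. Forward: Cp2TiCl (trivalent titanium, from Cp2TiCl2 and zinc) opens the epoxide of the epoxy cinnamyl ether A5 to the C1 radical, which closes 5-exo onto the alkene; after oxidation by iodine the titanium alkoxide oxygen captures the benzylic C6. The product A4 is identical with 15.

- Merits: two rings and three stereocentres relative to C2 form in one step, and the route from A5 to the furofuran iodide is shorter than the three steps from 12 to 15. In this respect it is better.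
- Weak points: the absolute configuration at C2 of A5 must come from separate asymmetric chemistry. The C1/C2 relationship from the radical closure is preferred, not enforced. The aryl iodide is exposed to a low-valent metal and zinc. The electron-rich rings are exposed to iodine. The titanium reagent is stoichiometric.
- Comparison: the chosen plan sets both bridgeheads by two anti additions to a rigid ring and uses only polar chemistry near the iodide.

**Alternative 3:** Cut benzofuran C2–C3. Forward: the aryldiazoacetate A7 (identical with 17) loses nitrogen at a chiral dirhodium tetracarboxylate and inserts into the ortho benzylic C–H to give the cis ester A6 (identical with 18).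

- Merits: it is the only direct catalytic entry to the cis-dihydrobenzofuran, and it uses the phenol protecting group as a building block.
- Weak points: as a strategy it says nothing about how the furofuran iodide is made, and it places its main stereochemical risk late.
- Comparison: it is not a rival. It is adopted unchanged as steps 10 to 12, and the chosen plan adds a convergent, auxiliary-controlled supply of 15. The late risk is shared by both.

Key step: step 6

## Route

Abbreviations: TIPS = triisopropylsilyl; Syr′ = 3,5-dimethoxy-4-(triisopropylsilyloxy)phenyl; Gua′ = 3-methoxy-4-(triisopropylsilyloxy)phenyl; Iod′ = 3-iodo-5-methoxy-4-(Gua′-methoxy)phenyl; Men = (1R,2S,5R)-2-isopropyl-5-methylcyclohexyl (l-menthyl). Furofuran locants are those of 3,7-dioxabicyclo[3.3.0]octane.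

Assumption on the sense of the carbene insertion: Rh2(S-PTTL)4 is taken to give the (2R,3S)-cis ester in the parent 2-benzyloxyphenyl series, so the (2S,3R) ester 18 calls for the mirror-image catalyst Rh2(R-PTTL)4, dirhodium tetrakis[N-phthaloyl-(R)-tert-leucinate]. If the sense is the reverse, the two catalysts change places and nothing else is altered.

Step 1
Reactants: 1 syringaldehyde (4-hydroxy-3,5-dimethoxybenzaldehyde)
Product: 2 3,5-dimethoxy-4-(triisopropylsilyloxy)benzaldehyde
Conditions: TIPSCl, imidazole, DMF, rt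
Reagents that add atoms: triisopropylsilyl chloride, CC(C)[Si](Cl)(C(C)C)C(C)C
Why: Imidazole-promoted O-silylation of a phenol; the bulky silyl ether should withstand n-BuLi, hydrides and amidine base and be removed last by fluoride.

Step 2
Reactants: 2 3,5-dimethoxy-4-(triisopropylsilyloxy)benzaldehyde
Product: 3 2-(Syr′)-1,3-dithiane
Conditions: HS(CH2)3SH, BF3·OEt2 (cat.), CH2Cl2, 0 °C
Reagents that add atoms: propane-1,3-dithiol, SCCCS
Why: Lewis-acid-catalysed dithioacetalisation of an aryl aldehyde; the hindered aryl silyl ether should tolerate catalytic BF3·OEt2 at 0 °C.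

Step 3
Reactants: 4 vanillin (4-hydroxy-3-methoxybenzaldehyde)
Product: 5 3-methoxy-4-(triisopropylsilyloxy)benzaldehyde
Conditions: TIPSCl, imidazole, DMF, rt
Reagents that add atoms: triisopropylsilyl chloride, CC(C)[Si](Cl)(C(C)C)C(C)C
Why: Phenol O-silylation as in step 1.

Step 4
Reactants: 5 3-methoxy-4-(triisopropylsilyloxy)benzaldehyde
Product: 6 (Gua′)methanol
Conditions: NaBH4, MeOH, 0 °C
Reagents that add atoms: none
Why: Borohydride reduction of an aryl aldehyde; the aryl silyl ether is stable in cold methanol.

Step 5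
Reactants: 6 (Gua′)methanol; 7 5-iodovanillin (4-hydroxy-3-iodo-5-methoxybenzaldehyde)
Product: 8 3-iodo-5-methoxy-4-(Gua′-methoxy)benzaldehyde
Conditions: PPh3, DIAD, THF, 0 °C to rt
Reagents that add atoms: none
Why: Mitsunobu etherification of an acidic phenol (para formyl, ortho iodo) with a primary benzylic alcohol; the neutral conditions avoid a labile para-silyloxybenzyl halide and base-induced silyl transfer.

Step 6
Reactants: 3 2-(Syr′)-1,3-dithiane; 9 (5R)-5-(Men-oxy)furan-2(5H)-one; 8 3-iodo-5-methoxy-4-(Gua′-methoxy)benzaldehyde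
Product: 12 (3S,4R,5R)-3-[hydroxy(Iod′)methyl]-4-[2-(Syr′)-1,3-dithian-2-yl]-5-(Men-oxy)oxolan-2-one (both carbinol epimers), via lithiated dithiane 10 (not isolated), via lithium enolate 11 (not isolated)
Conditions: 3, n-BuLi (slight deficit), THF, −78 to −20 °C; 9, −78 °C; 8, −78 °C; AcOH, −78 °C
Reagents that add atoms: none
Why: n-BuLi removes the dithiane C2–H of 3, and the sulfur-stabilised benzylic anion 10 adds 1,4 to butenolide 9, forming furofuran C5–C6 and lithium enolate 11. Enolate 11 then adds to the carbonyl group of 8, forming furofuran C1–C2; the closest known reaction type is the tandem conjugate addition–aldol of lithiated aryl dithioacetals with 5-alkoxy-2(5H)-furanones. No ring is closed: the lactone acetal of 9 persists as a temporary ring that holds the two new substituents trans, which becomes the cis ring fusion once the ring is reduced away. The centre at lactone C4 (furofuran C5) is controlled by the acetal centre of 9, whose menthyloxy group shields one face of the flat butenolide so that 10 enters anti to it (4R). The centre at lactone C3 (furofuran C1) is controlled by the dithianyl group just introduced, the aldehyde approaching the enolate anti to it (3S). The carbinol centre is not controlled and need not be, since it is set again in step 9. The step needs 1,4- rather than 1,2-addition, which the soft, hindered anion and the unsubstituted β-carbon secure. It also needs attack on the formyl group of 8 rather than on its aryl iodide, which is secured because no alkyllithium remains when 8 is added. Retro-aldol and proton transfer are held back by the low temperature, the cold acidic quench and the absence of α-hydrogens in 8.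

Step 7
Reactants: 12 (3S,4R,5R)-3-[hydroxy(Iod′)methyl]-4-[2-(Syr′)-1,3-dithian-2-yl]-5-(Men-oxy)oxolan-2-one
Product: 13 (3S,4R,5R)-3-[hydroxy(Iod′)methyl]-4-(Syr′-carbonyl)-5-(Men-oxy)oxolan-2-one
Conditions: Hg(ClO4)2·3H2O, CaCO3, THF/H2O, 0 °C
Reagents that add atoms: water, O
Why: Hydrolysis of a dithioacetal promoted by thiophilic divalent mercury and buffered by CaCO3, so that the acetal, the silyl ethers and the vanillyl ether stay intact. The centre α to the new ketone is trans to both ring neighbours and has no drive to epimerise.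

Step 8
Reactants: 13 (3S,4R,5R)-3-[hydroxy(Iod′)methyl]-4-(Syr′-carbonyl)-5-(Men-oxy)oxolan-2-one
Product: 14 (2R,3R)-2,3-bis(hydroxymethyl)-1-(Iod′)-4-(Syr′)butane-1,4-diol (carbinol epimers)
Conditions: LiBH4 (excess), THF, 0 °C to rt
Reagents that add atoms: none
Why: Hydride reduction of the ketone and of the lactone acetal: the reduced lactone opens, the hemiacetal expels menthol, and both aldehydes formed are reduced at once, which should leave the centres at C1 and C5 untouched. LiBH4 is chosen because it does not attack aryl iodides.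

Step 9
Reactants: 14 (2R,3R)-2,3-bis(hydroxymethyl)-1-(Iod′)-4-(Syr′)butane-1,4-diol
Product: 15 (1R,2S,5R,6S)-2-(Iod′)-6-(Syr′)-3,7-dioxabicyclo[3.3.0]octane
Conditions: MsCl, pyridine, CH2Cl2, 0 °C to rt
Reagents that add atoms: none
Why: Sulfonate-mediated double cyclodehydration of a 1,4-diaryl tetraol to the furofuran. The benzylic C–O bonds para to oxygen are labile once sulfonylated, so each oxolane should close through a benzylic cation captured by the CH2O oxygen on the neighbouring bridgehead. Each aryl group takes the exo side, trans to the substituent on C1 or C5, which sets C2 and C6 whatever the carbinol configurations of 14.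

Step 10
Reactants: 15 (1R,2S,5R,6S)-2-(Iod′)-6-(Syr′)-3,7-dioxabicyclo[3.3.0]octane
Product: 16 methyl 2-{3-methoxy-2-(Gua′-methoxy)-5-[(1R,2S,5R,6S)-6-(Syr′)-3,7-dioxabicyclo[3.3.0]oct-2-yl]phenyl}acetate
Conditions: BrZnCH2CO2Me (from BrCH2CO2Me, Zn, THF), Pd2(dba)3, XPhos, THF, 50 °C
Reagents that add atoms: bromo(2-methoxy-2-oxoethyl)zinc (Reformatsky reagent of methyl bromoacetate), COC(=O)C[Zn]Br
Why: Negishi coupling of an aryl iodide with a Reformatsky zinc enolate under zerovalent palladium and a bulky biarylphosphine; the neutral zinc reagent should leave silyl ethers, benzylic ethers and all stereocentres alone.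

Step 11
Reactants: 16 methyl 2-{3-methoxy-2-(Gua′-methoxy)-5-[(1R,2S,5R,6S)-6-(Syr′)-3,7-dioxabicyclo[3.3.0]oct-2-yl]phenyl}acetate
Product: 17 methyl 2-diazo-2-{3-methoxy-2-(Gua′-methoxy)-5-[(1R,2S,5R,6S)-6-(Syr′)-3,7-dioxabicyclo[3.3.0]oct-2-yl]phenyl}acetate
Conditions: p-ABSA, DBU, MeCN, 0 °C to rt
Reagents that add atoms: 4-acetamidobenzenesulfonyl azide (p-ABSA), CC(=O)Nc1ccc(cc1)S(=O)(=O)N=[N+]=[N-]
Why: Regitz diazo transfer to an arylacetate; anhydrous DBU should not cleave the hindered triisopropylsilyl aryl ethers.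

Step 12
Reactants: 17 methyl 2-diazo-2-{3-methoxy-2-(Gua′-methoxy)-5-[(1R,2S,5R,6S)-6-(Syr′)-3,7-dioxabicyclo[3.3.0]oct-2-yl]phenyl}acetate
Product: 18 methyl (2S,3R)-7-methoxy-2-(Gua′)-5-[(1R,2S,5R,6S)-6-(Syr′)-3,7-dioxabicyclo[3.3.0]oct-2-yl]-2,3-dihydro-1-benzofuran-3-carboxylate (2,3-cis)
Conditions: Rh2(R-PTTL)4 (cat.), toluene, −60 °C
Reagents that add atoms: none
Why: Intramolecular 1,5 C–H insertion of a donor/acceptor dirhodium carbene into the benzylic ether C–H, which is activated by the oxygen and the electron-rich arene, closing the dihydrofuran ring. The chiral carboxylate ligands select one benzylic hydrogen (benzofuran C2) and one carbene face (C3), and the concerted insertion at low temperature should deliver the cis ester under kinetic control. The furofuran centres are remote, so a minor product would be a separable diastereomer, not an enantiomer.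

Step 13
Reactants: 18 methyl (2S,3R)-7-methoxy-2-(Gua′)-5-[(1R,2S,5R,6S)-6-(Syr′)-3,7-dioxabicyclo[3.3.0]oct-2-yl]-2,3-dihydro-1-benzofuran-3-carboxylate
Product: 19 {(2S,3S)-7-methoxy-2-(Gua′)-5-[(1R,2S,5R,6S)-6-(Syr′)-3,7-dioxabicyclo[3.3.0]oct-2-yl]-2,3-dihydro-1-benzofuran-3-yl}methanol (2,3-cis)
Conditions: i-Bu2AlH, CH2Cl2, −78 to −40 °C; aq. potassium sodium tartrate
Reagents that add atoms: none
Why: Ester reduction by a Lewis-acidic, non-basic aluminium hydride at low temperature, so that the C3 hydrogen (benzylic and α to the ester) is not removed and the cis arrangement should persist. The descriptor at C3 changes from R to S only because the priorities change.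

Step 14
Reactants: 19 {(2S,3S)-7-methoxy-2-(Gua′)-5-[(1R,2S,5R,6S)-6-(Syr′)-3,7-dioxabicyclo[3.3.0]oct-2-yl]-2,3-dihydro-1-benzofuran-3-yl}methanol
Product: 20 (2S,3S)-2-(4-hydroxy-3-methoxyphenyl)-3-(hydroxymethyl)-7-methoxy-5-[(1R,2S,5R,6S)-6-(4-hydroxy-3,5-dimethoxyphenyl)-3,7-dioxabicyclo[3.3.0]oct-2-yl]-2,3-dihydro-1-benzofuran (the target)
Conditions: Bu4NF, AcOH, THF, 0 °C
Reagents that add atoms: none
Why: Fluoride cleavage of both aryl silyl ethers; buffering with acetic acid keeps the liberated phenols protonated, so quinone methide opening of the benzylic C–O bonds should not occur and no stereocentre is touched.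

## Compound list

1 | syringaldehyde | COc1cc(C=O)cc(OC)c1O | starting material
2 | 3,5-dimethoxy-4-(triisopropylsilyloxy)benzaldehyde | COc1cc(C=O)cc(OC)c1O[Si](C(C)C)(C(C)C)C(C)C | intermediate
3 | 2-[3,5-dimethoxy-4-(triisopropylsilyloxy)phenyl]-1,3-dithiane | COc1cc(C2SCCCS2)cc(OC)c1O[Si](C(C)C)(C(C)C)C(C)C | intermediate
4 | vanillin | COc1cc(C=O)ccc1O | starting material
5 | 3-methoxy-4-(triisopropylsilyloxy)benzaldehyde | COc1cc(C=O)ccc1O[Si](C(C)C)(C(C)C)C(C)C | intermediate
6 | [3-methoxy-4-(triisopropylsilyloxy)phenyl]methanol | COc1cc(CO)ccc1O[Si](C(C)C)(C(C)C)C(C)C | intermediate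
7 | 5-iodovanillin | COc1cc(C=O)cc(I)c1O | starting material
8 | 3-iodo-5-methoxy-4-{[3-methoxy-4-(triisopropylsilyloxy)phenyl]methoxy}benzaldehyde | COc1cc(C=O)cc(I)c1OCc1ccc(O[Si](C(C)C)(C(C)C)C(C)C)c(OC)c1 | intermediate
9 | (5R)-5-[(1R,2S,5R)-menthyloxy]furan-2(5H)-one | O=C1C=C[C@H](O[C@@H]2C[C@H](C)CC[C@H]2C(C)C)O1 | starting material
10 | 2-lithio-2-[3,5-dimethoxy-4-(triisopropylsilyloxy)phenyl]-1,3-dithiane | [Li]C1(SCCCS1)c1cc(OC)c(O[Si](C(C)C)(C(C)C)C(C)C)c(OC)c1 | intermediate
11 | lithium enolate of (4R,5R)-4-[2-(Syr′)-1,3-dithian-2-yl]-5-(Men-oxy)oxolan-2-one | [Li]OC1=C[C@@H](C2(SCCCS2)c2cc(OC)c(O[Si](C(C)C)(C(C)C)C(C)C)c(OC)c2)[C@H](O[C@@H]2C[C@H](C)CC[C@H]2C(C)C)O1 | intermediate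
12 | (3S,4R,5R)-3-[hydroxy(Iod′)methyl]-4-[2-(Syr′)-1,3-dithian-2-yl]-5-(Men-oxy)oxolan-2-one, carbinol epimers | O=C1O[C@@H](O[C@@H]2C[C@H](C)CC[C@H]2C(C)C)[C@H](C2(SCCCS2)c2cc(OC)c(O[Si](C(C)C)(C(C)C)C(C)C)c(OC)c2)[C@H]1C(O)c1cc(OC)c(OCc2ccc(O[Si](C(C)C)(C(C)C)C(C)C)c(OC)c2)c(I)c1 | intermediate
13 | (3S,4R,5R)-3-[hydroxy(Iod′)methyl]-4-(Syr′-carbonyl)-5-(Men-oxy)oxolan-2-one, carbinol epimers | O=C1O[C@@H](O[C@@H]2C[C@H](C)CC[C@H]2C(C)C)[C@H](C(=O)c2cc(OC)c(O[Si](C(C)C)(C(C)C)C(C)C)c(OC)c2)[C@H]1C(O)c1cc(OC)c(OCc2ccc(O[Si](C(C)C)(C(C)C)C(C)C)c(OC)c2)c(I)c1 | intermediate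
14 | (2R,3R)-2,3-bis(hydroxymethyl)-1-(Iod′)-4-(Syr′)butane-1,4-diol, carbinol epimers | OC[C@H](C(O)c1cc(OC)c(O[Si](C(C)C)(C(C)C)C(C)C)c(OC)c1)[C@H](CO)C(O)c1cc(OC)c(OCc2ccc(O[Si](C(C)C)(C(C)C)C(C)C)c(OC)c2)c(I)c1 | intermediate
15 | (1R,2S,5R,6S)-2-(Iod′)-6-(Syr′)-3,7-dioxabicyclo[3.3.0]octane | COc1cc([C@H]2OC[C@H]3[C@@H]2CO[C@@H]3c2cc(OC)c(O[Si](C(C)C)(C(C)C)C(C)C)c(OC)c2)cc(I)c1OCc1ccc(O[Si](C(C)C)(C(C)C)C(C)C)c(OC)c1 | intermediate
16 | methyl 2-{3-methoxy-2-(Gua′-methoxy)-5-[(1R,2S,5R,6S)-6-(Syr′)-3,7-dioxabicyclo[3.3.0]oct-2-yl]phenyl}acetate | COc1cc([C@H]2OC[C@H]3[C@@H]2CO[C@@H]3c2cc(OC)c(O[Si](C(C)C)(C(C)C)C(C)C)c(OC)c2)cc(CC(=O)OC)c1OCc1ccc(O[Si](C(C)C)(C(C)C)C(C)C)c(OC)c1 | intermediate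
17 | methyl 2-diazo-2-{3-methoxy-2-(Gua′-methoxy)-5-[(1R,2S,5R,6S)-6-(Syr′)-3,7-dioxabicyclo[3.3.0]oct-2-yl]phenyl}acetate | COc1cc([C@H]2OC[C@H]3[C@@H]2CO[C@@H]3c2cc(OC)c(O[Si](C(C)C)(C(C)C)C(C)C)c(OC)c2)cc(C(=[N+]=[N-])C(=O)OC)c1OCc1ccc(O[Si](C(C)C)(C(C)C)C(C)C)c(OC)c1 | intermediate
18 | methyl (2S,3R)-7-methoxy-2-(Gua′)-5-[(1R,2S,5R,6S)-6-(Syr′)-3,7-dioxabicyclo[3.3.0]oct-2-yl]-2,3-dihydro-1-benzofuran-3-carboxylate (cis) | COc1cc([C@H]2Oc3c(OC)cc([C@H]4OC[C@H]5[C@@H]4CO[C@@H]5c4cc(OC)c(O[Si](C(C)C)(C(C)C)C(C)C)c(OC)c4)cc3[C@H]2C(=O)OC)ccc1O[Si](C(C)C)(C(C)C)C(C)C | intermediate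
19 | {(2S,3S)-7-methoxy-2-(Gua′)-5-[(1R,2S,5R,6S)-6-(Syr′)-3,7-dioxabicyclo[3.3.0]oct-2-yl]-2,3-dihydro-1-benzofuran-3-yl}methanol (cis) | COc1cc([C@H]2Oc3c(OC)cc([C@H]4OC[C@H]5[C@@H]4CO[C@@H]5c4cc(OC)c(O[Si](C(C)C)(C(C)C)C(C)C)c(OC)c4)cc3[C@H]2CO)ccc1O[Si](C(C)C)(C(C)C)C(C)C | intermediate
20 | (2S,3S)-2-(4-hydroxy-3-methoxyphenyl)-3-(hydroxymethyl)-7-methoxy-5-[(1R,2S,5R,6S)-6-(4-hydroxy-3,5-dimethoxyphenyl)-3,7-dioxabicyclo[3.3.0]oct-2-yl]-2,3-dihydro-1-benzofuran | COc1cc([C@H]2Oc3c(OC)cc([C@H]4OC[C@H]5[C@@H]4CO[C@@H]5c4cc(OC)c(O)c(OC)c4)cc3[C@H]2CO)ccc1O | target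

## Step count and least certain steps

Total: 14 steps. Longest linear sequence: 12 steps (4 to 20 through steps 3, 4, 5, 6 to 14).

**Step 6 (key step).** The hindered enolate 11 may be trapped incompletely, by proton transfer or by retro-aldol on warming, and residual n-BuLi could exchange with the iodide of 8. The fallback separates the two bond formations and sets out from 3 and 9. The conjugate addition alone is quenched with NH4Cl to give (4R,5R)-4-[2-(Syr′)-1,3-dithian-2-yl]-5-(Men-oxy)oxolan-2-one F1, which is purified. F1 is deprotonated with LiN(i-Pr)2 at −78 °C, the enolate is transmetallated with ZnCl2 to hold the aldolate, and 8 is added. The sequence comes back to the route at 12.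

**Step 12.** Facial or cis/trans discrimination may erode, because the ether oxygen is flanked by a methoxy group and the carbene carbon, which twists the benzylic CH2 away from the usual geometry. A wrong sense at benzofuran C2 is met by the mirror-image catalyst, as stated in the assumption. For loss of cis selectivity the fallback sets out from the trans ester formed beside 18, methyl (2S,3S)-7-methoxy-2-(Gua′)-5-[(1R,2S,5R,6S)-6-(Syr′)-3,7-dioxabicyclo[3.3.0]oct-2-yl]-2,3-dihydro-1-benzofuran-3-carboxylate F2. F2 is converted to its ester enolate with LiN(SiMe3)2 at −78 °C and protonated kinetically with 2,6-di-tert-butyl-4-methylphenol on the face away from the C2 aryl group. This comes back to the route at 18.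

**Step 9.** Ring closure by displacement at the primary carbons, with retention at the benzylic carbons, may compete with benzylic ionisation. Both para oxygens are twisted by two ortho substituents and the iodine lowers donor strength, so the carbinol mixture of 14 could be carried into C2/C6 epimers. The fallback makes the benzylic carbons the only electrophiles: acid-catalysed cyclodehydration of 14 with catalytic camphorsulfonic acid in CH2Cl2 at 0 °C, with the primary hydroxyls free as nucleophiles. It sets out from 14 and comes back at 15; the vanillyl ether is the group to watch.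

**Step 10.** Transmetallation or reductive elimination at the ortho-alkoxy aryl iodide may be slow, giving protodeiodination or self-condensation of the zinc enolate. The fallback is the zerovalent-palladium-catalysed coupling of 15 with methyl diazoacetate (Pd(PPh3)4, Ag2CO3, Et3N, toluene, rt), which installs the diazo ester in one operation. It sets out from 15 and comes back at 17, bypassing 16.

**Step 7.** The new aryl ketone has its α-hydrogen β to the acetal carbon, so β-elimination of the acetal oxygen is possible, as is retro-aldol of the β-hydroxy lactone. The fallback reverses the order and sets out from 12. LiBH4 first gives (2R,3R)-2-[hydroxy(Iod′)methyl]-3-[2-(Syr′)-1,3-dithian-2-yl]butane-1,4-diol F3 with release of menthol. Hg(ClO4)2 and CaCO3 then give (2R,3R)-4-hydroxy-2-(hydroxymethyl)-3-[hydroxy(Iod′)methyl]-1-(Syr′)butan-1-one F4, in equilibrium with its cyclic hemiketal. NaBH4 reduces F4, and the sequence comes back to the route at 14.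

## Further compounds

F1 | step 6 | (4R,5R)-4-[2-(Syr′)-1,3-dithian-2-yl]-5-(Men-oxy)oxolan-2-one | O=C1C[C@@H](C2(SCCCS2)c2cc(OC)c(O[Si](C(C)C)(C(C)C)C(C)C)c(OC)c2)[C@H](O[C@@H]2C[C@H](C)CC[C@H]2C(C)C)O1
F2 | step 12 | methyl (2S,3S)-7-methoxy-2-(Gua′)-5-[(1R,2S,5R,6S)-6-(Syr′)-3,7-dioxabicyclo[3.3.0]oct-2-yl]-2,3-dihydro-1-benzofuran-3-carboxylate (trans) | COc1cc([C@H]2Oc3c(OC)cc([C@H]4OC[C@H]5[C@@H]4CO[C@@H]5c4cc(OC)c(O[Si](C(C)C)(C(C)C)C(C)C)c(OC)c4)cc3[C@@H]2C(=O)OC)ccc1O[Si](C(C)C)(C(C)C)C(C)C
F0 | step 9 | none | none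
F0 | step 10 | none | none
F3 | step 7 | (2R,3R)-2-[hydroxy(Iod′)methyl]-3-[2-(Syr′)-1,3-dithian-2-yl]butane-1,4-diol, carbinol epimers | OC[C@H](C1(SCCCS1)c1cc(OC)c(O[Si](C(C)C)(C(C)C)C(C)C)c(OC)c1)[C@H](CO)C(O)c1cc(OC)c(OCc2ccc(O[Si](C(C)C)(C(C)C)C(C)C)c(OC)c2)c(I)c1
F4 | step 7 | (2R,3R)-4-hydroxy-2-(hydroxymethyl)-3-[hydroxy(Iod′)methyl]-1-(Syr′)butan-1-one, carbinol epimers | OC[C@H](C(=O)c1cc(OC)c(O[Si](C(C)C)(C(C)C)C(C)C)c(OC)c1)[C@H](CO)C(O)c1cc(OC)c(OCc2ccc(O[Si](C(C)C)(C(C)C)C(C)C)c(OC)c2)c(I)c1
A1 | alternative 1 | (1R,2S,5R,6S)-2-(4-benzyloxy-3-iodo-5-methoxyphenyl)-6-(Syr′)-3,7-dioxabicyclo[3.3.0]octane | COc1cc([C@H]2OC[C@H]3[C@@H]2CO[C@@H]3c2cc(OC)c(O[Si](C(C)C)(C(C)C)C(C)C)c(OC)c2)cc(I)c1OCc1ccccc1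
A2 | alternative 1 | [(2S,3R)-2-(4-benzyloxy-3-iodo-5-methoxyphenyl)-2,3-dihydrofuran-3-yl]methanol | COc1cc([C@H]2OC=C[C@@H]2CO)cc(I)c1OCc1ccccc1
A3 | alternative 1 | [4-(dimethoxymethyl)-2,6-dimethoxyphenoxy]triisopropylsilane | COC(OC)c1cc(OC)c(O[Si](C(C)C)(C(C)C)C(C)C)c(OC)c1
A4 | alternative 2 | (1R,2S,5R,6S)-2-(Iod′)-6-(Syr′)-3,7-dioxabicyclo[3.3.0]octane (identical with 15) | COc1cc([C@H]2OC[C@H]3[C@@H]2CO[C@@H]3c2cc(OC)c(O[Si](C(C)C)(C(C)C)C(C)C)c(OC)c2)cc(I)c1OCc1ccc(O[Si](C(C)C)(C(C)C)C(C)C)c(OC)c1
A5 | alternative 2 | 2-{(R)-(Iod′)[(E)-3-(Syr′)prop-2-enyloxy]methyl}oxirane, either configuration at the oxirane carbon | COc1cc([C@@H](OC/C=C/c2cc(OC)c(O[Si](C(C)C)(C(C)C)C(C)C)c(OC)c2)C2CO2)cc(I)c1OCc1ccc(O[Si](C(C)C)(C(C)C)C(C)C)c(OC)c1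
A6 | alternative 3 | methyl (2S,3R)-7-methoxy-2-(Gua′)-5-[(1R,2S,5R,6S)-6-(Syr′)-3,7-dioxabicyclo[3.3.0]oct-2-yl]-2,3-dihydro-1-benzofuran-3-carboxylate (identical with 18) | COc1cc([C@H]2Oc3c(OC)cc([C@H]4OC[C@H]5[C@@H]4CO[C@@H]5c4cc(OC)c(O[Si](C(C)C)(C(C)C)C(C)C)c(OC)c4)cc3[C@H]2C(=O)OC)ccc1O[Si](C(C)C)(C(C)C)C(C)C
A7 | alternative 3 | methyl 2-diazo-2-{3-methoxy-2-(Gua′-methoxy)-5-[(1R,2S,5R,6S)-6-(Syr′)-3,7-dioxabicyclo[3.3.0]oct-2-yl]phenyl}acetate (identical with 17) | COc1cc([C@H]2OC[C@H]3[C@@H]2CO[C@@H]3c2cc(OC)c(O[Si](C(C)C)(C(C)C)C(C)C)c(OC)c2)cc(C(=[N+]=[N-])C(=O)OC)c1OCc1ccc(O[Si](C(C)C)(C(C)C)C(C)C)c(OC)c1
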